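**Plan**

1. Locants follow the azulenone numbering of the target: C1 carbinol with isopropyl, C3a angular methyl carbon, C4 ketone, C5=C6 with methyl on C6, C8 ester carbon, C8a ring-fusion CH. Ring A is the seven-membered ring, ring B the five-membered ring.
2. Retrosynthesis: the ester C(=O)–O bond at C8 is cut first; then C4–C5 and C5–C6 of ring A are cut and C4 is rejoined to C6, which contracts ring A to a trans-hydrindanone. This works because in ring A the ketone carbon C4 stands between the quaternary C3a and the C5H=C6(CH3) unit, so C5 can be inserted last into a six-membered ketone whose only α-hydrogen sits on the methyl-bearing carbon.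
3. The hydrindanone is cut at the α-methyl bond, at the ring CH2–CH2 bond made by enolate alkylation, at the isopropyl–carbinol bond, at the aldol bond and at the alkenyl–quaternary-carbon bond. This leads back to 3-methylcyclopent-2-en-1-one, an isopropenyl and an isopropyl Grignard reagent, benzyloxyacetaldehyde and 4-acetoxybenzoic acid.
4. Forward: ring B is bought; a conjugate addition–aldol sequence puts both side arms on it; the six-membered ring is closed by intramolecular alkylation; ring A is made last by one-carbon ring expansion; the ester is attached at the end.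
5. Stereochemistry: C3a from the catalytic asymmetric conjugate addition; C8a and C8 from the aldol step (attack trans to isopropenyl, anti adduct); C1 from isopropyl addition anti to the side chain; the ring expansion makes no stereocentre.

Key step: step 11

Assumption: the copper–ligand pair of step 1 is taken to deliver the isopropenyl group to the Si face of C3 of 1; should the sense of induction be opposite, the mirror-image ligand is used.
Remark: compounds 14–18 carry indene or azulene locants as named; C5 of 15, the cyclopropane carbons of 17 and the chlorine-bearing carbon of 18 are formed as mixtures and are left unassigned, because all are erased before 19.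

**Route**

Step 1
Reactants: 1 3-methylcyclopent-2-en-1-one; 2 prop-1-en-2-ylmagnesium bromide; 3 2-(benzyloxy)acetaldehyde
Product: 6 (2S,3S)-2-[(1R)-2-(benzyloxy)-1-hydroxyethyl]-3-methyl-3-(prop-1-en-2-yl)cyclopentan-1-one, via dimethyl(prop-1-en-2-yl)aluminium 4 (not isolated), via aluminium enolate 5 (not isolated)
Conditions: 2, Me2AlCl, Et2O/THF, −30 °C; then 1, Cu(O2CC4H3S) (copper thiophene-2-carboxylate, 10 mol %), (R,R)-Ph2PN[CH(CH3)(2-naphthyl)]2 (11 mol %), −30 °C; then 3, −78 → −40 °C; aq. potassium sodium tartrate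
Reagents that add atoms: none
Why: Copper-catalysed asymmetric conjugate addition of an alkenylaluminium reagent is a known way to quaternary β-carbons of cyclic enones and sets C3 (S) under ligand control, while the ring-locked (E)-aluminium enolate 5 should add to the aldehyde through a chair Zimmerman–Traxler aldol transition state on the face away from the larger isopropenyl group, setting C2 (S, side chain trans to isopropenyl) and the anti carbinol centre (1'R).

Step 2
Reactants: 6
Product: 7 (2S,3S)-2-[(1R)-2-(benzyloxy)-1-(tert-butyldimethylsilyloxy)ethyl]-3-methyl-3-(prop-1-en-2-yl)cyclopentan-1-one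
Conditions: TBSOTf, 2,6-lutidine, CH2Cl2, −78 °C
Reagents that add atoms: tert-butyldimethylsilyl trifluoromethanesulfonate, CC(C)(C)[Si](C)(C)OS(=O)(=O)C(F)(F)F
Why: Silyl ether formation with a silyl triflate and a hindered pyridine base is fast at low temperature and masks the aldol hydroxyl, so retro-aldol cleavage and alkoxide chemistry are excluded in step 3; no stereocentre is touched.

Step 3
Reactants: 7; 8 propan-2-ylmagnesium chloride
Product: 9 (1R,2S,3S)-2-[(1R)-2-(benzyloxy)-1-(tert-butyldimethylsilyloxy)ethyl]-3-methyl-1-(propan-2-yl)-3-(prop-1-en-2-yl)cyclopentan-1-ol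
Conditions: 8, anhydrous CeCl3, THF, −78 → −40 °C; aq. NH4Cl
Reagents that add atoms: none
Why: Organocerium 1,2-addition suppresses enolisation and β-hydride reduction of the hindered ketone, and the nucleophile should enter C1 anti to the large α-side chain on C2, giving the tertiary alcohol with its hydroxyl cis to that side chain (1R).

Step 4
Reactants: 9
Product: 10 {[(1R,2S,3S)-2-[(1R)-2-(benzyloxy)-1-(tert-butyldimethylsilyloxy)ethyl]-3-methyl-1-(propan-2-yl)-3-(prop-1-en-2-yl)cyclopentyl]oxy}triethylsilane
Conditions: TESOTf, 2,6-lutidine, CH2Cl2, 0 °C → rt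
Reagents that add atoms: triethylsilyl trifluoromethanesulfonate, CC[Si](CC)(CC)OS(=O)(=O)C(F)(F)F
Why: Silylation of the tertiary alcohol with the reactive triflate is standard, and it is needed because the free hydroxyl, cis to the side chain, would otherwise close a tetrahydrofuran on the later primary iodide.

Step 5
Reactants: 10
Product: 11 1-[(1S,2S,3R)-2-[(1R)-2-(benzyloxy)-1-(tert-butyldimethylsilyloxy)ethyl]-1-methyl-3-(propan-2-yl)-3-(triethylsilyloxy)cyclopentyl]ethan-1-one
Conditions: O3, CH2Cl2, −78 °C (Sudan Red end point); then PPh3, −78 °C → rt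
Reagents that add atoms: ozone, [O-][O+]=O
Why: Ozonolysis with reductive work-up cleaves the electron-rich 1,1-disubstituted alkene far faster than ozone attacks the benzyl ether, and it unveils the methyl ketone on the quaternary carbon.

Step 6
Reactants: 11
Product: 12 1-[(1S,2S,3R)-2-[(1R)-1-(tert-butyldimethylsilyloxy)-2-hydroxyethyl]-1-methyl-3-(propan-2-yl)-3-(triethylsilyloxy)cyclopentyl]ethan-1-one
Conditions: H2 (1 atm), 10% Pd/C, EtOAc, rt
Reagents that add atoms: none
Why: Hydrogenolysis of the benzyl ether over palladium in a neutral aprotic solvent should leave both silyl ethers and the hindered ketone untouched.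

Step 7
Reactants: 12
Product: 13 1-[(1S,2S,3R)-2-[(1R)-1-(tert-butyldimethylsilyloxy)-2-iodoethyl]-1-methyl-3-(propan-2-yl)-3-(triethylsilyloxy)cyclopentyl]ethan-1-one
Conditions: I2, PPh3, imidazole, CH2Cl2, 0 °C → rt
Reagents that add atoms: iodine, [I][I]
Why: Appel-type iodination converts the primary alcohol into the iodide under imidazole-buffered, non-acidic conditions that the silyl ethers tolerate.

Step 8
Reactants: 13
Product: 14 (1R,3aS,7S,7aS)-7-(tert-butyldimethylsilyloxy)-3a-methyl-1-(propan-2-yl)-1-(triethylsilyloxy)octahydro-4H-inden-4-one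
Conditions: LiN(i-Pr)2, THF/DMPU, −78 °C → rt
Reagents that add atoms: none
Why: Intramolecular enolate alkylation, a favoured 6-(enolendo)-exo-tet closure, forms the cyclohexanone because the ketone can enolise only at its methyl group; the trans ring fusion follows from the trans arrangement of acetyl group and side chain on the cyclopentane, with the silyloxy group equatorial in the chair-like transition state.

Step 9
Reactants: 14
Product: 15 (1R,3aS,7S,7aS)-7-(tert-butyldimethylsilyloxy)-3a,5-dimethyl-1-(propan-2-yl)-1-(triethylsilyloxy)octahydro-4H-inden-4-one (mixture at C5)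
Conditions: LiN(i-Pr)2, THF, −78 °C; then MeI, −78 → 0 °C
Reagents that add atoms: iodomethane, IC
Why: Kinetic enolate methylation can occur only at C5, the sole α-carbon bearing hydrogen, and the configuration of the new centre does not matter because step 10 flattens it.

Step 10
Reactants: 15
Product: 16 (1R,3aS,7S,7aS)-7-(tert-butyldimethylsilyloxy)-3a,5-dimethyl-1-(propan-2-yl)-1-(triethylsilyloxy)-4-(trimethylsilyloxy)-2,3,3a,6,7,7a-hexahydro-1H-indene
Conditions: TMSOTf, Et3N, CH2Cl2, 0 °C → rt
Reagents that add atoms: trimethylsilyl trifluoromethanesulfonate, C[Si](C)(C)OS(=O)(=O)C(F)(F)F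
Why: Soft enolisation with silyl triflate and amine gives the only enol ether this ketone can form, the tetrasubstituted one between C4 and C5, since the other α-carbon is quaternary.

Step 11
Reactants: 16
Product: 19 (1R,3aS,8S,8aS)-8-(tert-butyldimethylsilyloxy)-3a,6-dimethyl-1-(propan-2-yl)-1-(triethylsilyloxy)-2,3,3a,7,8,8a-hexahydroazulen-4(1H)-one, via siloxycyclopropane 17 (not isolated), via β-chloro ketone 18 (not isolated)
Conditions: Et2Zn, CH2I2, CH2Cl2, 0 °C → rt; then FeCl3, DMF, 0 °C → rt; then NaOAc, MeOH, reflux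
Reagents that add atoms: diiodomethane, C(I)I
Why: The zinc carbenoid from Et2Zn and CH2I2 adds CH2 in a concerted [2+1] manner to the electron-rich C4=C5 enol ether of 16 to give 17; FeCl3 (trivalent iron) then takes one electron from 17, the cyclopropane bond shared with the six-membered ring breaks to leave the ketone and a tertiary radical on the methyl-bearing carbon, a second FeCl3 transfers chlorine to that radical (both end as FeCl2, divalent iron), and acetate removes HCl from 18 by an E1cB path toward the only acidic CH2. The closest known reaction type is the Saegusa-type one-carbon ring expansion of 1-siloxybicyclo[n.1.0]alkanes to cycloalk-2-enones, preceded by a Furukawa-type Simmons–Smith cyclopropanation. The three-membered ring closes by cheletropic [2+1] addition, whereas the seven-membered ring A is never closed as such: it results from enlargement of the six-membered ring when the bond common to the two fused rings of the bicyclo[4.1.0]heptane is cut. No lasting stereocentre is made, since the two cyclopropane carbons and the chlorine-bearing carbon are formed as mixtures and are all erased, and the four existing centres lie outside the reacting atoms. The step needs cleavage of the internal rather than an external cyclopropane bond, which the methyl group secures by making internal cleavage give a tertiary radical with relief of bicyclic strain, and it needs a single enol ether regioisomer, which the quaternary angular carbon secures by leaving hydrogen on one α-carbon only.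

Step 12
Reactants: 19
Product: 20 (1R,3aS,8S,8aS)-1,8-dihydroxy-3a,6-dimethyl-1-(propan-2-yl)-2,3,3a,7,8,8a-hexahydroazulen-4(1H)-one
Conditions: HF·pyridine, pyridine, THF, 0 °C → rt
Reagents that add atoms: none
Why: Fluoride-mediated desilylation with buffered HF·pyridine removes both silyl ethers without base, so the enone and the tertiary alcohol are not endangered.

Step 13
Reactants: 20; 21 4-acetoxybenzoic acid
Product: 22 (1R,3aS,8S,8aS)-1-hydroxy-3a,6-dimethyl-4-oxo-1-(propan-2-yl)-1,2,3,3a,4,7,8,8a-octahydroazulen-8-yl 4-acetoxybenzoate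
Conditions: N,N'-dicyclohexylcarbodiimide, DMAP, CH2Cl2, 0 °C → rt
Reagents that add atoms: none
Why: Carbodiimide (Steglich) esterification with DMAP should acylate the secondary hydroxyl only, the tertiary hydroxyl beside the isopropyl group being too hindered to react.

Step 14
Reactants: 22
Product: 23 (1R,3aS,8S,8aS)-1-hydroxy-3a,6-dimethyl-4-oxo-1-(propan-2-yl)-1,2,3,3a,4,7,8,8a-octahydroazulen-8-yl 4-hydroxybenzoate (CNP0210039.1)
Conditions: NH4OAc, MeOH/H2O, rt
Reagents that add atoms: none
Why: A phenyl acetate is cleaved by mild methanolysis much faster than the benzoate of a secondary alcohol, and the near-neutral ammonium acetate medium avoids base-induced vinylogous β-elimination of the aroyloxy group from the enone.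

**Compound list**

1 | 3-methylcyclopent-2-en-1-one | CC1=CC(=O)CC1 | starting material
2 | prop-1-en-2-ylmagnesium bromide | CC(=C)[Mg]Br | starting material
3 | 2-(benzyloxy)acetaldehyde | O=CCOCc1ccccc1 | starting material
4 | dimethyl(prop-1-en-2-yl)aluminium | CC(=C)[Al](C)C | intermediate
5 | dimethyl{[(3S)-3-methyl-3-(prop-1-en-2-yl)cyclopent-1-en-1-yl]oxy}aluminium (aluminium enolate) | CC(=C)[C@@]1(C)CCC(O[Al](C)C)=C1 | intermediate
6 | (2S,3S)-2-[(1R)-2-(benzyloxy)-1-hydroxyethyl]-3-methyl-3-(prop-1-en-2-yl)cyclopentan-1-one | CC(=C)[C@@]1(C)CCC(=O)[C@@H]1[C@@H](O)COCc1ccccc1 | intermediate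
7 | (2S,3S)-2-[(1R)-2-(benzyloxy)-1-(tert-butyldimethylsilyloxy)ethyl]-3-methyl-3-(prop-1-en-2-yl)cyclopentan-1-one | CC(=C)[C@@]1(C)CCC(=O)[C@@H]1[C@@H](O[Si](C)(C)C(C)(C)C)COCc1ccccc1 | intermediate
8 | propan-2-ylmagnesium chloride | CC(C)[Mg]Cl | starting material
9 | (1R,2S,3S)-2-[(1R)-2-(benzyloxy)-1-(tert-butyldimethylsilyloxy)ethyl]-3-methyl-1-(propan-2-yl)-3-(prop-1-en-2-yl)cyclopentan-1-ol | CC(=C)[C@@]1(C)CC[C@@](O)(C(C)C)[C@@H]1[C@@H](O[Si](C)(C)C(C)(C)C)COCc1ccccc1 | intermediate
10 | {[(1R,2S,3S)-2-[(1R)-2-(benzyloxy)-1-(tert-butyldimethylsilyloxy)ethyl]-3-methyl-1-(propan-2-yl)-3-(prop-1-en-2-yl)cyclopentyl]oxy}triethylsilane | CC(=C)[C@@]1(C)CC[C@@](O[Si](CC)(CC)CC)(C(C)C)[C@@H]1[C@@H](O[Si](C)(C)C(C)(C)C)COCc1ccccc1 | intermediate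
11 | 1-[(1S,2S,3R)-2-[(1R)-2-(benzyloxy)-1-(tert-butyldimethylsilyloxy)ethyl]-1-methyl-3-(propan-2-yl)-3-(triethylsilyloxy)cyclopentyl]ethan-1-one | CC(=O)[C@@]1(C)CC[C@@](O[Si](CC)(CC)CC)(C(C)C)[C@@H]1[C@@H](O[Si](C)(C)C(C)(C)C)COCc1ccccc1 | intermediate
12 | 1-[(1S,2S,3R)-2-[(1R)-1-(tert-butyldimethylsilyloxy)-2-hydroxyethyl]-1-methyl-3-(propan-2-yl)-3-(triethylsilyloxy)cyclopentyl]ethan-1-one | CC(=O)[C@@]1(C)CC[C@@](O[Si](CC)(CC)CC)(C(C)C)[C@@H]1[C@@H](O[Si](C)(C)C(C)(C)C)CO | intermediate
13 | 1-[(1S,2S,3R)-2-[(1R)-1-(tert-butyldimethylsilyloxy)-2-iodoethyl]-1-methyl-3-(propan-2-yl)-3-(triethylsilyloxy)cyclopentyl]ethan-1-one | CC(=O)[C@@]1(C)CC[C@@](O[Si](CC)(CC)CC)(C(C)C)[C@@H]1[C@@H](O[Si](C)(C)C(C)(C)C)CI | intermediate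
14 | (1R,3aS,7S,7aS)-7-(tert-butyldimethylsilyloxy)-3a-methyl-1-(propan-2-yl)-1-(triethylsilyloxy)octahydro-4H-inden-4-one (trans-fused) | C1C(=O)[C@@]2(C)CC[C@@](O[Si](CC)(CC)CC)(C(C)C)[C@@H]2[C@@H](O[Si](C)(C)C(C)(C)C)C1 | intermediate
15 | (1R,3aS,7S,7aS)-7-(tert-butyldimethylsilyloxy)-3a,5-dimethyl-1-(propan-2-yl)-1-(triethylsilyloxy)octahydro-4H-inden-4-one (mixture at C5) | CC1C(=O)[C@@]2(C)CC[C@@](O[Si](CC)(CC)CC)(C(C)C)[C@@H]2[C@@H](O[Si](C)(C)C(C)(C)C)C1 | intermediate
16 | (1R,3aS,7S,7aS)-7-(tert-butyldimethylsilyloxy)-3a,5-dimethyl-1-(propan-2-yl)-1-(triethylsilyloxy)-4-(trimethylsilyloxy)-2,3,3a,6,7,7a-hexahydro-1H-indene | CC1=C(O[Si](C)(C)C)[C@@]2(C)CC[C@@](O[Si](CC)(CC)CC)(C(C)C)[C@@H]2[C@@H](O[Si](C)(C)C(C)(C)C)C1 | intermediate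
17 | siloxycyclopropane: CH2 adduct across C4=C5 of 16 (tricyclic; both cyclopropane faces; other centres as in 16) | CC12CC1(O[Si](C)(C)C)[C@@]3(C)CC[C@@](O[Si](CC)(CC)CC)(C(C)C)[C@@H]3[C@@H](O[Si](C)(C)C(C)(C)C)C2 | intermediate
18 | (1R,3aS,8S,8aS)-8-(tert-butyldimethylsilyloxy)-6-chloro-3a,6-dimethyl-1-(propan-2-yl)-1-(triethylsilyloxy)octahydroazulen-4(1H)-one (mixture at C6) | CC1(Cl)CC(=O)[C@@]2(C)CC[C@@](O[Si](CC)(CC)CC)(C(C)C)[C@@H]2[C@@H](O[Si](C)(C)C(C)(C)C)C1 | intermediate
19 | (1R,3aS,8S,8aS)-8-(tert-butyldimethylsilyloxy)-3a,6-dimethyl-1-(propan-2-yl)-1-(triethylsilyloxy)-2,3,3a,7,8,8a-hexahydroazulen-4(1H)-one | CC1=CC(=O)[C@@]2(C)CC[C@@](O[Si](CC)(CC)CC)(C(C)C)[C@@H]2[C@@H](O[Si](C)(C)C(C)(C)C)C1 | intermediate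
20 | (1R,3aS,8S,8aS)-1,8-dihydroxy-3a,6-dimethyl-1-(propan-2-yl)-2,3,3a,7,8,8a-hexahydroazulen-4(1H)-one | CC1=CC(=O)[C@@]2(C)CC[C@@](O)(C(C)C)[C@@H]2[C@@H](O)C1 | intermediate
21 | 4-acetoxybenzoic acid | CC(=O)Oc1ccc(cc1)C(O)=O | starting material
22 | (1R,3aS,8S,8aS)-1-hydroxy-3a,6-dimethyl-4-oxo-1-(propan-2-yl)-1,2,3,3a,4,7,8,8a-octahydroazulen-8-yl 4-acetoxybenzoate | CC1=CC(=O)[C@@]2(C)CC[C@@](O)(C(C)C)[C@@H]2[C@@H](OC(=O)c2ccc(OC(C)=O)cc2)C1 | intermediate
23 | (1R,3aS,8S,8aS)-1-hydroxy-3a,6-dimethyl-4-oxo-1-(propan-2-yl)-1,2,3,3a,4,7,8,8a-octahydroazulen-8-yl 4-hydroxybenzoate | CC1=CC(=O)[C@@]2(C)CC[C@@](O)(C(C)C)[C@@H]2[C@@H](OC(=O)c2ccc(O)cc2)C1 | target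

**Step count and risks**

Total step count: 14. Longest linear sequence: 14 steps (1 to 23).

Steps most likely to fail:

Step 1. One operation has to deliver three selectivities: enantiofacial transfer of the alkenyl group, discrimination of the two enolate faces by methyl against isopropenyl, and anti rather than syn bond formation at the carbinol carbon. A loose or equilibrating aluminium aldolate would erode the last two. The fallback sets out from 1 (with 2) and comes back at 6. The conjugate addition is run as before, but enolate 5 is trapped with TMSOTf as the trimethylsilyl enol ether F1, which can be purified and assayed for enantiomeric purity. Silicon–boron exchange with Bu2BOTf in CH2Cl2 at −78 °C would give the dibutylboron enolate F2. Its aldol addition to 3 passes through a tight boron-centred chair transition state, which is reliably anti for ring-locked (E)-enolates and more sensitive to the steric difference between the two faces; buffered aqueous work-up should then give 6.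

Step 11. Carbenoid transfer to a tetrasubstituted enol ether beside a quaternary carbon may be sluggish, and the Lewis-acidic iron chloride may strip silyl ethers or open the cyclopropane unselectively. The fallback sets out from 16 and comes back at 19, and it inserts the same carbon between the same two atoms. Dibromocarbene (CHBr3, KOt-Bu, pentane, −20 °C → rt) is far more electrophilic than the zinc carbenoid and should give the dibromo(siloxy)cyclopropane F3. On warming, F3 loses bromide with disrotatory opening of the three-membered ring and desilylation, which is the classical dihalocarbene ring expansion of enol ethers, to give the 5-bromo enone F4. Palladium-catalysed formate hydrogenolysis of the carbon–bromine bond (Pd(OAc)2, PPh3, HCO2H, Et3N, DMF, 60 °C) should then give 19.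

Step 3. The branched Grignard reagent may enolise the hindered ketone, which is followed by β-elimination of the silyloxy group, or it may reduce the ketone by β-hydride transfer instead of adding. The fallback sets out from 7 and comes back at 9. The slimmer, non-reducing sp2 nucleophile 2 is added with CeCl3 (THF, −78 °C) to give the bis-isopropenyl tertiary alcohol F5, with the same facial preference. Hydroxyl-directed hydrogenation with [Ir(cod)(PCy3)(py)]PF6 and H2 (CH2Cl2, 0 °C) should then saturate only the alkene next to the hydroxyl; the other isopropenyl group, on the opposite ring face and beside a quaternary carbon, and the benzyl ether should be left intact, giving 9.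

**Further compounds**

F1 | step 1 | trimethyl{[(3S)-3-methyl-3-(prop-1-en-2-yl)cyclopent-1-en-1-yl]oxy}silane | CC(=C)[C@@]1(C)CCC(O[Si](C)(C)C)=C1
F2 | step 1 | dibutyl{[(3S)-3-methyl-3-(prop-1-en-2-yl)cyclopent-1-en-1-yl]oxy}borane | CC(=C)[C@@]1(C)CCC(OB(CCCC)CCCC)=C1
F3 | step 11 | dibromo(siloxy)cyclopropane: CBr2 adduct across C4=C5 of 16 (both cyclopropane faces; other centres as in 16) | CC12C(Br)(Br)C1(O[Si](C)(C)C)[C@@]3(C)CC[C@@](O[Si](CC)(CC)CC)(C(C)C)[C@@H]3[C@@H](O[Si](C)(C)C(C)(C)C)C2
F4 | step 11 | (1R,3aS,8S,8aS)-5-bromo-8-(tert-butyldimethylsilyloxy)-3a,6-dimethyl-1-(propan-2-yl)-1-(triethylsilyloxy)-2,3,3a,7,8,8a-hexahydroazulen-4(1H)-one | CC1=C(Br)C(=O)[C@@]2(C)CC[C@@](O[Si](CC)(CC)CC)(C(C)C)[C@@H]2[C@@H](O[Si](C)(C)C(C)(C)C)C1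
F5 | step 3 | (1S,2S,3S)-2-[(1R)-2-(benzyloxy)-1-(tert-butyldimethylsilyloxy)ethyl]-3-methyl-1,3-di(prop-1-en-2-yl)cyclopentan-1-ol | CC(=C)[C@@]1(C)CC[C@@](O)(C(C)=C)[C@@H]1[C@@H](O[Si](C)(C)C(C)(C)C)COCc1ccccc1
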